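**Retrosynthetic overview**
1. Target 12 comes from tribenzyl ether 11 by global hydrogenolysis.
2. 11 is cut at the C2–C1' bond of the apigenin unit: a C2-zincated chromone (α-alkoxyvinyl metal = masked acyl anion / β-acylvinyl anion; the normally electrophilic chromone C2 used as nucleophile) is cross-coupled with aryl bromide 6.
3. 6 comes from quinol 4 by O8-arylation with a diaryliodonium salt; 4 comes from 7-O-benzylacacetin 2 by para-hydroxylation (Elbs).
4. Chromone 9 comes from acetophenone 7 by enaminone annulation.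
5. Ring order: both rings of the acacetin unit are bought intact; the only ring formed is the pyranone of the apigenin unit (step 4), before the fragment union (step 5).

Assumption: the target has no stereocentre (achiral), so there is no configuration to set; acacetin, 1-[2,4-bis(benzyloxy)-6-hydroxyphenyl]ethanone and bis(4-bromophenyl)iodonium triflate are taken as catalogue starting materials.

**Step 1**
Reactants: 1 acacetin, 5,7-dihydroxy-2-(4-methoxyphenyl)-4H-chromen-4-one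
Product: 2 7-(benzyloxy)-5-hydroxy-2-(4-methoxyphenyl)-4H-chromen-4-one
Conditions: BnBr (1.05 equiv), K2CO3 (1.1 equiv), acetone, reflux
Reagents that add atoms: benzyl bromide, BrCc1ccccc1
Why: Williamson etherification; the 7-OH is the most acidic, non-chelated phenol while the 5-OH is locked in a hydrogen bond to C4=O, so mono-benzylation goes to O7.

**Step 2**
Reactants: 2 7-(benzyloxy)-5-hydroxy-2-(4-methoxyphenyl)-4H-chromen-4-one
Product: 4 7-(benzyloxy)-5,8-dihydroxy-2-(4-methoxyphenyl)-4H-chromen-4-one, via potassium aryl sulfate 3 (not isolated)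
Conditions: K2S2O8 (1.5 equiv), aq KOH/pyridine, 15–20 °C, 24 h; acidify to pH 5 and filter off unreacted 2 (recycled); then aq HCl, 85 °C, 30 min, under Ar
Reagents that add atoms: potassium peroxodisulfate, [K+].[K+].[O-]S(=O)(=O)OOS(=O)(=O)[O-]
Why: Elbs persulfate oxidation; the 5-phenoxide attacks the peroxide oxygen through its para carbon C8 (the only free position para to O5), and acid hydrolysis of the aryl sulfate gives the quinol, as in the classical nuclear oxidation of 5-hydroxy-7-alkoxyflavones.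

**Step 3**
Reactants: 4 7-(benzyloxy)-5,8-dihydroxy-2-(4-methoxyphenyl)-4H-chromen-4-one; 5 bis(4-bromophenyl)iodonium triflate
Product: 6 7-(benzyloxy)-8-(4-bromophenoxy)-5-hydroxy-2-(4-methoxyphenyl)-4H-chromen-4-one
Conditions: t-BuOK (1.05 equiv), degassed THF, 0 °C; then 5 (1.1 equiv), 40 °C, Ar
Reagents that add atoms: none
Why: Metal-free O-arylation of a phenoxide with a diaryliodonium salt (ligand coupling at iodine(III)); the 8-OH is the non-chelated, more acidic and more nucleophilic phenol, the symmetric salt removes any aryl-transfer selectivity issue, and the reaction tolerates di-ortho-substituted phenoxides.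

**Step 4**
Reactants: 7 1-[2,4-bis(benzyloxy)-6-hydroxyphenyl]ethan-1-one
Product: 9 5,7-bis(benzyloxy)-4H-chromen-4-one, via enaminone 8 (not isolated)
Conditions: DMF-DMA (2 equiv), toluene, 100 °C; evaporate; then AcOH, 90 °C
Reagents that add atoms: N,N-dimethylformamide dimethyl acetal, COC(OC)N(C)C
Why: Condensation of the methyl ketone with DMF-DMA gives the enaminone, and acid-mediated intramolecular oxa-Michael addition with loss of dimethylamine closes the pyranone (standard enaminone chromone annulation).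

**Step 5**
Reactants: 9 5,7-bis(benzyloxy)-4H-chromen-4-one; 6 7-(benzyloxy)-8-(4-bromophenoxy)-5-hydroxy-2-(4-methoxyphenyl)-4H-chromen-4-one
Product: 11 7-(benzyloxy)-8-{4-[5,7-bis(benzyloxy)-4-oxo-4H-chromen-2-yl]phenoxy}-5-hydroxy-2-(4-methoxyphenyl)-4H-chromen-4-one, via 2-chromonylzinc chloride 10 (not isolated)
Conditions: 9 (1.8 equiv), TMPZnCl·LiCl (1.9 equiv, no MgCl2 or BF3 added), THF, 25 °C, 1 h; then 6 (1.0 equiv), Pd(OAc)2 (4 mol%), SPhos (8 mol%), THF, 50 °C
Reagents that add atoms: none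
Why: Directed C2–H zincation of the chromone with the hindered zinc amide gives an α-alkoxyvinyl zinc species (a masked acyl anion / β-acylvinyl anion, i.e. the normally electrophilic C2 with reversed polarity), which undergoes Negishi cross-coupling with the aryl bromide carbon; organozinc halides with Pd/SPhos tolerate the ketones, ethers and the chelated 5-OH (the excess zinc reagent covers any protonation).

**Step 6**
Reactants: 11 7-(benzyloxy)-8-{4-[5,7-bis(benzyloxy)-4-oxo-4H-chromen-2-yl]phenoxy}-5-hydroxy-2-(4-methoxyphenyl)-4H-chromen-4-one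
Product: 12 8-[4-(5,7-dihydroxy-4-oxo-4H-chromen-2-yl)phenoxy]-5,7-dihydroxy-2-(4-methoxyphenyl)-4H-chromen-4-one (target, achiral)
Conditions: H2 (1 atm), 10% Pd/C, THF–MeOH, rt
Reagents that add atoms: none
Why: Catalytic hydrogenolysis of the three aryl benzyl ethers; the aryl methyl ether, the diaryl ether and both flavone enones survive at 1 atm and rt, and the neutral conditions avoid Wessely–Moser isomerisation of the 5,7-dihydroxy-8-aryloxy ring.

**Compound list**
1 | acacetin, 5,7-dihydroxy-2-(4-methoxyphenyl)-4H-chromen-4-one | COc1ccc(-c2cc(=O)c3c(O)cc(O)cc3o2)cc1 | starting material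
2 | 7-(benzyloxy)-5-hydroxy-2-(4-methoxyphenyl)-4H-chromen-4-one | COc1ccc(-c2cc(=O)c3c(O)cc(OCc4ccccc4)cc3o2)cc1 | intermediate
3 | potassium 7-(benzyloxy)-5-hydroxy-2-(4-methoxyphenyl)-4-oxo-4H-chromen-8-yl sulfate | COc1ccc(-c2cc(=O)c3c(O)cc(OCc4ccccc4)c(OS(=O)(=O)[O-])c3o2)cc1.[K+] | intermediate (not isolated)
4 | 7-(benzyloxy)-5,8-dihydroxy-2-(4-methoxyphenyl)-4H-chromen-4-one | COc1ccc(-c2cc(=O)c3c(O)cc(OCc4ccccc4)c(O)c3o2)cc1 | intermediate
5 | bis(4-bromophenyl)iodonium trifluoromethanesulfonate | Brc1ccc([I+]c2ccc(Br)cc2)cc1.[O-]S(=O)(=O)C(F)(F)F | starting material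
6 | 7-(benzyloxy)-8-(4-bromophenoxy)-5-hydroxy-2-(4-methoxyphenyl)-4H-chromen-4-one | COc1ccc(-c2cc(=O)c3c(O)cc(OCc4ccccc4)c(Oc4ccc(Br)cc4)c3o2)cc1 | intermediate
7 | 1-[2,4-bis(benzyloxy)-6-hydroxyphenyl]ethan-1-one | CC(=O)c1c(O)cc(OCc2ccccc2)cc1OCc1ccccc1 | starting material
8 | (E)-1-[2,4-bis(benzyloxy)-6-hydroxyphenyl]-3-(dimethylamino)prop-2-en-1-one | CN(C)/C=C/C(=O)c1c(O)cc(OCc2ccccc2)cc1OCc1ccccc1 | intermediate (not isolated)
9 | 5,7-bis(benzyloxy)-4H-chromen-4-one | O=c1ccoc2cc(OCc3ccccc3)cc(OCc3ccccc3)c12 | intermediate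
10 | [5,7-bis(benzyloxy)-4-oxo-4H-chromen-2-yl]zinc chloride–lithium chloride complex | O=c1cc([Zn]Cl)oc2cc(OCc3ccccc3)cc(OCc3ccccc3)c12.[Li+].[Cl-] | intermediate (not isolated)
11 | 7-(benzyloxy)-8-{4-[5,7-bis(benzyloxy)-4-oxo-4H-chromen-2-yl]phenoxy}-5-hydroxy-2-(4-methoxyphenyl)-4H-chromen-4-one | COc1ccc(-c2cc(=O)c3c(O)cc(OCc4ccccc4)c(Oc4ccc(-c5cc(=O)c6c(OCc7ccccc7)cc(OCc7ccccc7)cc6o5)cc4)c3o2)cc1 | intermediate
12 | 8-[4-(5,7-dihydroxy-4-oxo-4H-chromen-2-yl)phenoxy]-5,7-dihydroxy-2-(4-methoxyphenyl)-4H-chromen-4-one | COc1ccc(-c2cc(=O)c3c(O)cc(O)c(Oc4ccc(-c5cc(=O)c6c(O)cc(O)cc6o5)cc4)c3o2)cc1 | target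

**Totals**
Total step count: 6. Longest linear sequence: 5 (steps 1, 2, 3, 5, 6).

**Steps most likely to fail, and fallbacks**

Step 2 (Elbs oxidation: low conversion, over-oxidation to the 5,8-quinone). The fallback sets out from 2 and comes back at 4. The 5-OH of 2 is benzylated (BnBr, K2CO3, DMF, 80 °C) to 5,7-bis(benzyloxy)-2-(4-methoxyphenyl)-4H-chromen-4-one F1. With O5 alkylated, electrophilic iodination (I2, CF3CO2Ag, CH2Cl2) goes to C8 and gives 5,7-bis(benzyloxy)-8-iodo-2-(4-methoxyphenyl)-4H-chromen-4-one F2. Pd-catalysed hydroxylation (Pd2(dba)3, t-BuXPhos, KOH, dioxane–H2O, 80 °C) gives 5,7-bis(benzyloxy)-8-hydroxy-2-(4-methoxyphenyl)-4H-chromen-4-one F3. Selective cleavage of the peri 5-O-benzyl group (BCl3, CH2Cl2, −78 °C) then returns 4.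

Step 3 (O8 versus O5 selectivity, oxidation of the quinol by iodine(III), aryne side path). The fallback sets out from 4 and comes back at 6. SNAr of the 8-phenoxide on 1-fluoro-4-nitrobenzene (K2CO3, DMF, 70 °C, Ar) gives 7-(benzyloxy)-5-hydroxy-2-(4-methoxyphenyl)-8-(4-nitrophenoxy)-4H-chromen-4-one F4. Reduction (Fe, NH4Cl, EtOH–H2O, 70 °C) gives 8-(4-aminophenoxy)-7-(benzyloxy)-5-hydroxy-2-(4-methoxyphenyl)-4H-chromen-4-one F5. Sandmeyer bromination (t-BuONO, CuBr2, MeCN, 0 °C to rt) gives 6.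

Step 5 (protonation of the zinc reagent by the 5-OH, slow coupling of the hindered electron-rich bromide). The fallback sets out from 9 and 6 and comes back at 11, with the roles of the coupling partners inverted. The zinc species 10 made from 9 is quenched with I2 (THF, 0 °C) to give 5,7-bis(benzyloxy)-2-iodo-4H-chromen-4-one F6. Bromide 6 is converted by Miyaura borylation (B2pin2, Pd(dppf)Cl2, KOAc, dioxane, 90 °C) into 7-(benzyloxy)-5-hydroxy-2-(4-methoxyphenyl)-8-[4-(4,4,5,5-tetramethyl-1,3,2-dioxaborolan-2-yl)phenoxy]-4H-chromen-4-one F7. Suzuki coupling of the two (Pd(PPh3)4, K3PO4, dioxane–H2O, 80 °C) gives 11. This answers a failed coupling only; it still relies on the C2-zincation of 9.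

**Further compounds**
F1 | step 2 | 5,7-bis(benzyloxy)-2-(4-methoxyphenyl)-4H-chromen-4-one | COc1ccc(-c2cc(=O)c3c(OCc4ccccc4)cc(OCc4ccccc4)cc3o2)cc1
F2 | step 2 | 5,7-bis(benzyloxy)-8-iodo-2-(4-methoxyphenyl)-4H-chromen-4-one | COc1ccc(-c2cc(=O)c3c(OCc4ccccc4)cc(OCc4ccccc4)c(I)c3o2)cc1
F3 | step 2 | 5,7-bis(benzyloxy)-8-hydroxy-2-(4-methoxyphenyl)-4H-chromen-4-one | COc1ccc(-c2cc(=O)c3c(OCc4ccccc4)cc(OCc4ccccc4)c(O)c3o2)cc1
F4 | step 3 | 7-(benzyloxy)-5-hydroxy-2-(4-methoxyphenyl)-8-(4-nitrophenoxy)-4H-chromen-4-one | COc1ccc(-c2cc(=O)c3c(O)cc(OCc4ccccc4)c(Oc4ccc([N+](=O)[O-])cc4)c3o2)cc1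
F5 | step 3 | 8-(4-aminophenoxy)-7-(benzyloxy)-5-hydroxy-2-(4-methoxyphenyl)-4H-chromen-4-one | COc1ccc(-c2cc(=O)c3c(O)cc(OCc4ccccc4)c(Oc4ccc(N)cc4)c3o2)cc1
F6 | step 5 | 5,7-bis(benzyloxy)-2-iodo-4H-chromen-4-one | O=c1cc(I)oc2cc(OCc3ccccc3)cc(OCc3ccccc3)c12
F7 | step 5 | 7-(benzyloxy)-5-hydroxy-2-(4-methoxyphenyl)-8-[4-(4,4,5,5-tetramethyl-1,3,2-dioxaborolan-2-yl)phenoxy]-4H-chromen-4-one | COc1ccc(-c2cc(=O)c3c(O)cc(OCc4ccccc4)c(Oc4ccc(B5OC(C)(C)C(C)(C)O5)cc4)c3o2)cc1
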